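## Retrosynthetic overview

1. Target ⇐ one-pot cleavage of the aryl methyl ether and the methyl ester ⇐ catalyst-controlled hydrogenation of the C14=C15 allylic alcohol (sets C15) ⇐ a tetralin ester.
2. Ring B is the only ring made and is closed last. The C4–C10 bond is formed by oxidative phenol umpolung: the ring-A cation (a phenoxenium ion) is trapped by the C4=C11 olefin, and the C11 cation is quenched by a 1,2-hydride shift. This is the same order of events as in the terpene cyclase that builds the serrulatane skeleton, and this one step sets C4 and C11.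
3. Cyclisation substrate ⇐ B-alkyl Suzuki coupling (C3–C4 bond) of an (R)-3-arylbut-1-ene with a (Z)-vinyl iodide.
4. Arene half ⇐ methyl 2,3-dihydroxybenzoate (ring A is bought aromatic and fully oxygenated) by O-crotylation, enantioselective aromatic Claisen rearrangement (sets C1) and O-methylation.
5. Olefin half ⇐ propargyl alcohol + homoprenyl bromide by copper-catalysed carbomagnesiation/iodination, then SeO2 oxidation of the E-methyl group.

Atom labels: C1–C20 are serrulatane positions. C1 = ArCH(CH3); C4 = ArCH bearing the side chain; C5 = aromatic CH; C6 = C–CO2R; C7, C8 = C–O; C9 (bonded to C1) and C10 (bonded to C4) = ring-fusion carbons; C11 = CH(CH2OH); C18 = its CH2OH carbon; C15 = CH(CH3)CH2OH.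

Assumption: the sense of induction of the chiral boron controller (step 2) and of the iridium catalyst (step 8) is assigned by analogy; if the first run shows the opposite sense, the antipodal controller or ligand, equally available, is used.

## Route

Step 1
Reactants: 1 methyl 2,3-dihydroxybenzoate; 2 (2E)-but-2-en-1-ol
Product: 3 methyl 3-{[(2E)-but-2-en-1-yl]oxy}-2-hydroxybenzoate
Conditions: PPh3, DIAD, THF, 0 °C → rt
Reagents that add atoms: none
Why: Mitsunobu etherification, in which the 2-OH is locked in a hydrogen bond to the ester carbonyl so that only the 3-OH is alkylated, and the SN2 displacement at the primary allylic carbon keeps the E geometry that the next step needs.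

Step 2
Reactants: 3 methyl 3-{[(2E)-but-2-en-1-yl]oxy}-2-hydroxybenzoate
Product: 4 methyl 4-[(2R)-but-3-en-2-yl]-2,3-dihydroxybenzoate
Conditions: (4R,5R)-2-bromo-4,5-diphenyl-1,3-bis(4-methylbenzenesulfonyl)-1,3,2-diazaborolidine (1.5 equiv, preformed), Et3N (1.5 equiv), CH2Cl2, −45 → −20 °C; aqueous work-up
Reagents that add atoms: none
Why: enantioselective aromatic Claisen rearrangement promoted by a stoichiometric chiral boron Lewis acid, in which the free 2-OH binds boron covalently, boron chelates the allyl ether oxygen, and the [3,3] shift runs through a chair transition state to the only free ortho position (C9) with one face of the (E)-crotyl terminus shielded by the C2-symmetric bis-sulfonamide, so that C1 is formed R.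

Step 3
Reactants: 4 methyl 4-[(2R)-but-3-en-2-yl]-2,3-dihydroxybenzoate
Product: 5 methyl 4-[(2R)-but-3-en-2-yl]-2-hydroxy-3-methoxybenzoate
Conditions: MeI (1.1 equiv), K2CO3 (1.1 equiv), acetone, rt
Reagents that add atoms: iodomethane, CI
Why: Williamson etherification that is selective for the 3-OH because the 2-OH remains hydrogen-bonded to the ester, leaving free exactly the phenol (C7–OH) that is para to C10 for the key step; no stereocentre is touched.

Step 4
Reactants: 6 5-bromo-2-methylpent-2-ene; 7 prop-2-yn-1-ol
Product: 10 (2Z)-2-(iodomethylidene)-6-methylhept-5-en-1-ol, via (4-methylpent-3-en-1-yl)magnesium bromide 8 (not isolated), via chelated alkenylmagnesium alkoxide 9 (not isolated)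
Conditions: Mg, THF (gives 8, 2.2 equiv); 7, CuI (10 mol %), THF, −10 °C → rt; I2 (1.2 equiv), −78 → 0 °C; 1 M HCl
Reagents that add atoms: iodine, II
Why: copper-catalysed anti-carbomagnesiation of propargyl alcohol (Duboudin–Jousseaume reaction), in which the alkyl group adds to the internal carbon and magnesium is held on the terminal carbon cis to CH2O in a five-membered chelate, so that iodinolysis with retention gives only the Z iodide.

Step 5
Reactants: 10 (2Z)-2-(iodomethylidene)-6-methylhept-5-en-1-ol
Product: 11 (2Z,5E)-2-(iodomethylidene)-6-methylhept-5-ene-1,7-diol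
Conditions: SeO2 (0.5 equiv), t-BuOOH (3 equiv), salicylic acid (10 mol %), CH2Cl2, 0 °C → rt
Reagents that add atoms: tert-butyl hydroperoxide, CC(C)(C)OO; selenium dioxide, O=[Se]=O
Why: selenium dioxide allylic oxidation (ene reaction then [2,3]-sigmatropic shift), which attacks the electron-rich terminal trisubstituted olefin in preference to the deactivated iodoalkene and hydroxylates its E-methyl group to give the (E)-allylic alcohol.

Step 6
Reactants: 5 methyl 4-[(2R)-but-3-en-2-yl]-2-hydroxy-3-methoxybenzoate; 11 (2Z,5E)-2-(iodomethylidene)-6-methylhept-5-ene-1,7-diol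
Product: 13 methyl 2-hydroxy-4-[(2R,5Z,9E)-11-hydroxy-6-(hydroxymethyl)-10-methylundeca-5,9-dien-2-yl]-3-methoxybenzoate, via B-alkyl-9-BBN adduct 12 (not isolated)
Conditions: 9-BBN-H (2.2 equiv; one equivalent is taken up by the phenol as ArO–BBN and released in the aqueous base), THF, 0 °C → rt; then 11, Pd(dppf)Cl2 (5 mol %), AsPh3 (10 mol %), aq. K3PO4 (3 equiv), DMF, rt
Reagents that add atoms: none
Why: anti-Markovnikov hydroboration of the terminal vinyl group followed by B-alkyl Suzuki–Miyaura coupling, which forms the C3–C4 bond with retention of the Z olefin geometry, creates no stereocentre and leaves C1 untouched.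

Step 7
Reactants: 13 methyl 2-hydroxy-4-[(2R,5Z,9E)-11-hydroxy-6-(hydroxymethyl)-10-methylundeca-5,9-dien-2-yl]-3-methoxybenzoate
Product: 15 methyl (5R,8S)-8-[(2S,5E)-1,7-dihydroxy-6-methylhept-5-en-2-yl]-3-hydroxy-4-methoxy-5-methyl-5,6,7,8-tetrahydronaphthalene-2-carboxylate, via C18 aldehyde 14 (not isolated)
Conditions: PhI(OAc)2 (1.0 equiv), (CF3)2CHOH (0.01 M), −20 °C, 10 min; evaporate at 0 °C; NaBH4, MeOH, 0 °C
Reagents that add atoms: none
Why: Proposed new method: the C7 phenol is oxidised by PhI(OAc)2 in HFIP to a phenoxenium ion (aryl-λ3-iodane fragmentation), its para carbon C10 (free, and the only ring-A position besides the hindered, fully substituted C8 that the tether can reach through a six-membered transition state) is attacked by C4 of the (Z)-olefin in a 6-exo Markovnikov cation–olefin closure, the β-hydroxy tertiary C11 cation is quenched by a 1,2-hydride shift from C18 anti to the new C10–C4 bond (semipinacol termination) so that the Z geometry becomes the 4S,11S relationship, the C1 methyl group (pseudoaxial to avoid A(1,3) strain with the C8 methoxy group) and the incoming C11 branch take up the trans-diaxial arrangement across the forming ring so that C4 is formed S, rearomatisation gives aldehyde 14 and NaBH4 reduces it before C11 can epimerise; the closest known reaction type is the hypervalent-iodine-mediated oxidative Prins–pinacol cyclisation of phenols (aromatic ring umpolung), here with capture at an unsubstituted para position and hydride rather than carbon migration.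

Step 8
Reactants: 15 methyl (5R,8S)-8-[(2S,5E)-1,7-dihydroxy-6-methylhept-5-en-2-yl]-3-hydroxy-4-methoxy-5-methyl-5,6,7,8-tetrahydronaphthalene-2-carboxylate
Product: 16 methyl (5R,8S)-8-[(2S,6S)-1,7-dihydroxy-6-methylheptan-2-yl]-3-hydroxy-4-methoxy-5-methyl-5,6,7,8-tetrahydronaphthalene-2-carboxylate
Conditions: [Ir(cod)(L*)]BArF (2 mol %; L* = chiral pyridine–phosphinite N,P ligand), H2 (50 bar), CH2Cl2, rt
Reagents that add atoms: none
Why: iridium-catalysed asymmetric hydrogenation of an (E)-2-methylalk-2-en-1-ol, the only olefin left, in which the chiral N,P ligand selects the olefin face (reagent control, because C15 is remote from the existing centres) and gives 15S.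

Step 9
Reactants: 16 methyl (5R,8S)-8-[(2S,6S)-1,7-dihydroxy-6-methylheptan-2-yl]-3-hydroxy-4-methoxy-5-methyl-5,6,7,8-tetrahydronaphthalene-2-carboxylate
Product: 17 (5R,8S)-8-[(2S,6S)-1,7-dihydroxy-6-methylheptan-2-yl]-3,4-dihydroxy-5-methyl-5,6,7,8-tetrahydronaphthalene-2-carboxylic acid
Conditions: AlCl3 (10 equiv), EtSH, CH2Cl2, 0 °C → rt; 1 M HCl
Reagents that add atoms: none
Why: hard-acid/soft-nucleophile dealkylation, in which aluminium chelated between the C7 phenoxide and the neighbouring methoxy and ester oxygens activates both O–CH3 bonds for SN2 attack by ethanethiol, so that the catechol and the carboxylic acid are released together while the primary alcohols and the four stereocentres are untouched.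

## Compound list

1 | methyl 2,3-dihydroxybenzoate | COC(=O)c1cccc(O)c1O | starting material
2 | (2E)-but-2-en-1-ol | C/C=C/CO | starting material
3 | methyl 3-{[(2E)-but-2-en-1-yl]oxy}-2-hydroxybenzoate | COC(=O)c1cccc(OC/C=C/C)c1O | intermediate
4 | methyl 4-[(2R)-but-3-en-2-yl]-2,3-dihydroxybenzoate | C=C[C@@H](C)c1ccc(C(=O)OC)c(O)c1O | intermediate
5 | methyl 4-[(2R)-but-3-en-2-yl]-2-hydroxy-3-methoxybenzoate | C=C[C@@H](C)c1ccc(C(=O)OC)c(O)c1OC | intermediate
6 | 5-bromo-2-methylpent-2-ene | CC(C)=CCCBr | starting material
7 | prop-2-yn-1-ol | C#CCO | starting material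
8 | (4-methylpent-3-en-1-yl)magnesium bromide | CC(C)=CCC[Mg]Br | intermediate
9 | [(1Z)-2-{[(bromomagnesio)oxy]methyl}-6-methylhepta-1,5-dien-1-yl]magnesium bromide | Br[Mg]/C=C(\CO[Mg]Br)CCC=C(C)C | intermediate
10 | (2Z)-2-(iodomethylidene)-6-methylhept-5-en-1-ol | I/C=C(\CO)CCC=C(C)C | intermediate
11 | (2Z,5E)-2-(iodomethylidene)-6-methylhept-5-ene-1,7-diol | I/C=C(\CO)CC/C=C(\C)CO | intermediate
12 | methyl 4-[(2R)-4-(9-borabicyclo[3.3.1]nonan-9-yl)butan-2-yl]-2-hydroxy-3-methoxybenzoate (drawn with free OH; carried as the O–BBN borinate until the base is added) | COC(=O)c1ccc([C@H](C)CCB2C3CCCC2CCC3)c(OC)c1O | intermediate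
13 | methyl 2-hydroxy-4-[(2R,5Z,9E)-11-hydroxy-6-(hydroxymethyl)-10-methylundeca-5,9-dien-2-yl]-3-methoxybenzoate | COC(=O)c1ccc([C@H](C)CC/C=C(\CO)CC/C=C(\C)CO)c(OC)c1O | intermediate
14 | methyl (5R,8S)-3-hydroxy-8-[(2S,5E)-7-hydroxy-6-methyl-1-oxohept-5-en-2-yl]-4-methoxy-5-methyl-5,6,7,8-tetrahydronaphthalene-2-carboxylate | OC/C(C)=C/CC[C@H](C=O)[C@@H]1CC[C@@H](C)c2c1cc(C(=O)OC)c(O)c2OC | intermediate
15 | methyl (5R,8S)-8-[(2S,5E)-1,7-dihydroxy-6-methylhept-5-en-2-yl]-3-hydroxy-4-methoxy-5-methyl-5,6,7,8-tetrahydronaphthalene-2-carboxylate | OC/C(C)=C/CC[C@H](CO)[C@@H]1CC[C@@H](C)c2c1cc(C(=O)OC)c(O)c2OC | intermediate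
16 | methyl (5R,8S)-8-[(2S,6S)-1,7-dihydroxy-6-methylheptan-2-yl]-3-hydroxy-4-methoxy-5-methyl-5,6,7,8-tetrahydronaphthalene-2-carboxylate | C[C@H](CO)CCC[C@H](CO)[C@@H]1CC[C@@H](C)c2c1cc(C(=O)OC)c(O)c2OC | intermediate
17 | (5R,8S)-8-[(2S,6S)-1,7-dihydroxy-6-methylheptan-2-yl]-3,4-dihydroxy-5-methyl-5,6,7,8-tetrahydronaphthalene-2-carboxylic acid | C[C@H](CO)CCC[C@H](CO)[C@@H]1CC[C@@H](C)c2c1cc(C(=O)O)c(O)c2O | target

## Step count and risks

Total step count: 9 (steps 1–3 and 4–5 are two branches that meet in step 6).
Longest linear sequence: 7 steps (1, 2, 3, 6, 7, 8, 9).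

The three steps most likely to fail:

**Step 7 (oxidative cyclisation).** This is a new reaction, and four things are open: ipso attack at the methoxy-bearing C8 instead of C10; over-oxidation of the product phenol to a para-quinone methide, which would erase C4; the 1,4-trans face selectivity; and the anti course of the hydride shift. Diastereomers would be separated at 15.

The fallback drops the oxidant and uses the arene as the nucleophile. It sets out from 13. MnO2 oxidises both allylic alcohols to the bis-enal methyl 4-[(2R,5Z,9E)-6-formyl-10-methyl-11-oxoundeca-5,9-dien-2-yl]-2-hydroxy-3-methoxybenzoate F3. A chiral primary-amine salt (9-amino-9-deoxy-epi-cinchona alkaloid·2 TFA) then activates the C18 enal as its iminium ion, and C10, para to the free phenol, adds to C4 in an intramolecular Friedel–Crafts conjugate addition. The catalyst controls C4, enamine protonation sets C11, and a wrong C11 epimer can be equilibrated at the aldehyde stage. This gives the dialdehyde methyl (5R,8S)-3-hydroxy-4-methoxy-5-methyl-8-[(2S,5E)-6-methyl-1,7-dioxohept-5-en-2-yl]-5,6,7,8-tetrahydronaphthalene-2-carboxylate F4. Luche reduction (NaBH4, CeCl3) of both aldehydes comes back to the route at 15.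

**Step 2 (enantioselective Claisen).** The ester carbonyl can compete with the allyl ether oxygen for boron, which would lower rate and ee.

The fallback replaces reagent control by chirality transfer. It sets out from 1. Mitsunobu reaction with (2R,3E)-pent-3-en-2-ol (inversion) gives the ether methyl 2-hydroxy-3-{[(2S,3E)-pent-3-en-2-yl]oxy}benzoate F1. Thermal Claisen rearrangement (N,N-diethylaniline, 180 °C) through a chair transition state with the methyl group equatorial transfers the C–O chirality to C1 and gives methyl 2,3-dihydroxy-4-[(2R,3E)-pent-3-en-2-yl]benzoate F2. Ethenolysis (Hoveyda–Grubbs II, ethylene) cuts the propenyl group back to vinyl and comes back to the route at 4.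

**Step 8 (late asymmetric hydrogenation).** C15 is remote, so a low ee would give an epimer that is hard to separate, and it would do so on advanced material.

The fallback sets C15 by enzyme-controlled protonation instead of by a metal hydride. It sets out from 15. MnO2 oxidises only the allylic alcohol to the enal methyl (5R,8S)-3-hydroxy-8-[(2S,5E)-1-hydroxy-6-methyl-7-oxohept-5-en-2-yl]-4-methoxy-5-methyl-5,6,7,8-tetrahydronaphthalene-2-carboxylate F5. An (S)-selective ene-reductase of the Old Yellow Enzyme family (NADPH, glucose/glucose dehydrogenase recycling) reduces the C=C bond to the aldehyde methyl (5R,8S)-3-hydroxy-8-[(2S,6S)-1-hydroxy-6-methyl-7-oxoheptan-2-yl]-4-methoxy-5-methyl-5,6,7,8-tetrahydronaphthalene-2-carboxylate F6. This is reduced in the same pot (alcohol dehydrogenase or NaBH4) before it can racemise, and the sequence comes back to the route at 16.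

## Further compounds

F1 | step 2 | methyl 2-hydroxy-3-{[(2S,3E)-pent-3-en-2-yl]oxy}benzoate | COC(=O)c1cccc(O[C@@H](C)/C=C/C)c1O
F2 | step 2 | methyl 2,3-dihydroxy-4-[(2R,3E)-pent-3-en-2-yl]benzoate | COC(=O)c1ccc([C@H](C)/C=C/C)c(O)c1O
F3 | step 7 | methyl 4-[(2R,5Z,9E)-6-formyl-10-methyl-11-oxoundeca-5,9-dien-2-yl]-2-hydroxy-3-methoxybenzoate | COC(=O)c1ccc([C@H](C)CC/C=C(\C=O)CC/C=C(\C)C=O)c(OC)c1O
F4 | step 7 | methyl (5R,8S)-3-hydroxy-4-methoxy-5-methyl-8-[(2S,5E)-6-methyl-1,7-dioxohept-5-en-2-yl]-5,6,7,8-tetrahydronaphthalene-2-carboxylate | O=C/C(C)=C/CC[C@H](C=O)[C@@H]1CC[C@@H](C)c2c1cc(C(=O)OC)c(O)c2OC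
F5 | step 8 | methyl (5R,8S)-3-hydroxy-8-[(2S,5E)-1-hydroxy-6-methyl-7-oxohept-5-en-2-yl]-4-methoxy-5-methyl-5,6,7,8-tetrahydronaphthalene-2-carboxylate | O=C/C(C)=C/CC[C@H](CO)[C@@H]1CC[C@@H](C)c2c1cc(C(=O)OC)c(O)c2OC
F6 | step 8 | methyl (5R,8S)-3-hydroxy-8-[(2S,6S)-1-hydroxy-6-methyl-7-oxoheptan-2-yl]-4-methoxy-5-methyl-5,6,7,8-tetrahydronaphthalene-2-carboxylate | C[C@H](C=O)CCC[C@H](CO)[C@@H]1CC[C@@H](C)c2c1cc(C(=O)OC)c(O)c2OC
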